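# Proposed synthesis of 2-O-acetylzeylenone (12) from the microbial bromobenzene diol

Convention: in the discussion the ring atoms carry the locants of the target in every intermediate. C1 is the quaternary carbinol with the CH2O branch, C2 the acetoxy carbon, C3 the benzoyloxy carbon, C4=C5 the alkene and C6 the carbonyl carbon. Systematic names in the steps and lists use their own locants.

Assumption: diol 1 is taken as the enantiopure commercial fermentation product of bromobenzene, extracted from its buffered suspension just before use.

## Analysis of the target

Target 12 is a single six-membered carbocycle, a cyclohex-2-enone with oxygen on four contiguous ring carbons (C6, C1, C2, C3) and an exocyclic CH2O on C1. The three stereocentres are contiguous: C1 (S), C2 (S) and C3 (R). The tertiary C1 hydroxyl is cis to the C2 acetate, and the C2 acetate is trans to the C3 benzoate. Four oxygens carry three different acyl states (free tertiary OH, primary benzoate, secondary acetate, allylic secondary benzoate), so acyl migration between neighbouring oxygens threatens every basic step. The α-hydroxy-β-acyloxy ketone can fragment by retro-aldol cleavage and the γ-acyloxy enone can eliminate, which argues for neutral or weakly acidic conditions late in the route. The main difficulty is that every cyclohexadiene on the way is one elimination from a benzene ring, while a tertiary carbinol must be built next to the ketone. The strategy rests on three features of the structure: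

- The C1–O and C6–O bonds are vicinal and lie on the face of the C2 oxygen, so one syn addition to a C1=C6 alkene, steered by a free C2 hydroxyl, can deliver both.
- C2 has the configuration of the bromine-proximal carbinol of diol 1, and the bromine of 1 sits on the carbon that must carry the CH2O branch.
- Only C3 is opposite in configuration to 1, and it can be inverted safely only after C1 has become sp3.

## Retrosynthetic reasoning

**12 to 11.** The acetyl C–O bond at C2 is cut last. The C2 hydroxyl must stay free until the dihydroxylation, because it is the directing group. An acetate placed earlier would sit next to free hydroxyls and migrate. The forward step must acylate the secondary C2 hydroxyl of zeylenone 11 and leave the tertiary C1 hydroxyl alone.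

**11 to 9 and 10.** The C3–O ester bond is cut with inversion, leading to the all-cis triol enone 9 and benzoic acid 10. This disconnection is placed after the dihydroxylation on purpose. An activated hydroxyl next to a cyclohexa-1,3-diene ionises and the ring aromatises, so a Mitsunobu inversion at the diene stage is not defensible, although it would save two steps on paper. In 9 the carbon C1 is quaternary, aromatisation is impossible, and the allyl cation is destabilised by the enone, so a clean SN2 displacement can be expected. The forward step must esterify only the allylic C3 hydroxyl, with inversion.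

**9 to 8.** The O–Si bond at C3 is restored. The silyl ether keeps the C3 oxygen inert through coupling, osmylation and oxidation, and it prevents this second allylic carbinol from being oxidised.

**8 to 7.** The C6 carbonyl is traced back to the C6 carbinol. In 7 this is the only free allylic hydroxyl, so a mild allylic oxidation is enough and no protecting group is needed at C1 or C2.

**7 to 5 (key disconnection).** The C1–O and C6–O bonds are cut together, giving diene 5 with a free C2 hydroxyl. Cutting here brings two oxygens and the quaternary stereocentre from one reagent, and it returns to a ring whose carbons all come from an arene. The forward reaction must choose C1=C6 over C4=C5 and the face of the C2 hydroxyl.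

**5 to 4.** The primary benzoate C–O bond is cut. It is formed after the coupling, so that the palladium step never meets an allylic ester on a cyclohexadiene, which zerovalent palladium would ionise with aromatisation.

**4 to 2 and 3.** The C1–CH2 bond is cut to the vinyl bromide 2 and the hydroxymethyl stannane 3. The bromine of the microbial diol is the natural handle for this bond, and the neutral Stille conditions suit an acid-sensitive dienol.

**2 to 1.** The O–Si bond at the distal oxygen is cut. The forward silylation must distinguish the two secondary hydroxyls of 1; the proximal one is flanked by the C–Br carbon and is the slower.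

## Alternatives that were turned down

**Alternative 1:** The C1–C2 bond is disconnected by ring contraction to the acyl cyclopentenol A2, which carries the future C1 as a ketone on its carbinol carbon. In the forward sense a chelating Lewis acid holds carbinol and carbonyl oxygen syn, and C2 shifts from the carbinol carbon to the acyl carbon to give the cyclohexenone A1.
- For it: A1 already holds the enone, the tertiary carbinol and the trans C2/C3 relationship in their final configuration. On this point it is stronger than the chosen route, which needs a late inversion at C3.
- Against it: the carbinol carbon of A2 has two ring bonds that can migrate. The vinyl carbon has the higher migratory aptitude, and C2 is deactivated by its silyloxy group, so the wrong ring expansion is a real risk in an equilibrating reaction. The configuration at C1 depends on the carbinol stereocentre of A2, which must be made selectively although it is destroyed. A2 is a densely substituted enantiopure cyclopentene that needs a multistep synthesis of its own, and A1 still needs two benzyl-type ethers and a silyl ether exchanged for two benzoates and an acetate.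
- Comparison: the chosen route builds no ring, reaches its key precursor 5 in three steps from 1, and carries the final primary benzoate from step 3 on.

**Alternative 2:** The C1–C2 and C5–C6 bonds are disconnected to the dienophile 2-(benzoyloxy)acrolein A4 and the diene (E)-1-acetoxybuta-1,3-diene A5. A chiral primary ammonium salt activates A4 as its iminium ion, and an ortho-selective [4+2] cycloaddition gives the aldehyde A3.
- For it: the ring and the C1/C2 stereocentres arise catalytically from two small achiral partners, and the C2 acetate is in place from the start. In convergence and in avoiding a fermentation product it is stronger than the chosen route.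
- Against it: A3 has no oxygen at C3 or C6 and its alkene lies at C3=C4. After reduction of the aldehyde and an O-to-O benzoyl shift, the route would still need a C3 oxygen with alkene transposition and oxidation of C6. C6 is an unactivated methylene next to a quaternary carbon, so this means several oxidation steps with new selectivity problems. The enantiomeric purity depends on the catalyst.
- Comparison: the chosen route starts from an arene-derived ring that already has the right unsaturation, and places the C1 and C6 oxygens in one step.

**Alternative 3:** The C2–O bond is disconnected to the prochiral dienol A7. A chiral vanadium bishydroxamate catalyst with an alkyl hydroperoxide epoxidises one of the two enantiotopic alkenes syn to the tertiary hydroxyl and gives the epoxy alcohol A6.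
- For it: one catalytic step sets C1 and C2, and trans opening of the epoxide at C3 by a benzoate nucleophile would give the trans C2/C3 pattern without any inversion. On this point it is as strong as or stronger than the chosen route.
- Against it: A7 is a doubly allylic tertiary alcohol that loses water to an aromatic ring with traces of acid, and it is not trivial to prepare. A6 still has a methylene at C4 and its alkene at C5=C6, so the enone must come from an allylic oxidation with transposition. The enantiomeric purity again depends on the catalyst.
- Comparison: the chosen route takes its absolute configuration from the enantiopure diol 1 and obtains the C6 oxygen together with the C1 oxygen.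

Key step: step 4

## Route

Step 1
Reactants: 1 (1S,2S)-3-bromocyclohexa-3,5-diene-1,2-diol
Product: 2 (1S,6S)-2-bromo-6-[(tert-butyldimethylsilyl)oxy]cyclohexa-2,4-dien-1-ol
Conditions: TBSCl (1.05 equiv), imidazole, DMF, −20 → 0 °C
Reagents that add atoms: tert-butyldimethylsilyl chloride, CC(C)(C)[Si](C)(C)Cl
Why: Regioselective silylation of the less hindered distal hydroxyl; the proximal hydroxyl is flanked by the C–Br carbon and reacts more slowly, the usual selectivity pattern of 3-substituted arene cis-diols. No stereocentre is touched, and a silyl ether, unlike an ester, is inert to zerovalent palladium in step 2.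

Step 2
Reactants: 2 (1S,6S)-2-bromo-6-[(tert-butyldimethylsilyl)oxy]cyclohexa-2,4-dien-1-ol; 3 (tributylstannyl)methanol
Product: 4 (1R,6S)-6-[(tert-butyldimethylsilyl)oxy]-2-(hydroxymethyl)cyclohexa-2,4-dien-1-ol
Conditions: Pd(PPh3)4 (5 mol%), 1,4-dioxane, degassed, 80 °C; aq. KF work-up
Reagents that add atoms: none
Why: Stille coupling: zerovalent palladium inserts into the vinyl C–Br bond, the hydroxymethyl group is transferred from tin in preference to butyl, and reductive elimination forms the C1–CH2 bond. The conditions are neutral, and neither the free hydroxyl nor the silyl ether is a leaving group for π-allyl formation, so the dienol should survive; the descriptor at the carbinol changes from S to R only because the priorities change.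

Step 3
Reactants: 4 (1R,6S)-6-[(tert-butyldimethylsilyl)oxy]-2-(hydroxymethyl)cyclohexa-2,4-dien-1-ol
Product: 5 [(5S,6R)-5-[(tert-butyldimethylsilyl)oxy]-6-hydroxycyclohexa-1,3-dien-1-yl]methyl benzoate
Conditions: BzCl (1.05 equiv), pyridine, CH2Cl2, −40 → −10 °C
Reagents that add atoms: benzoyl chloride, O=C(Cl)c1ccccc1
Why: Chemoselective acylation of the primary allylic hydroxyl; the secondary C2 hydroxyl lies between the substituted C1 and the silyloxy-bearing C3 and is much slower at low temperature. The ester enters only after the palladium step.

Step 4
Reactants: 5 [(5S,6R)-5-[(tert-butyldimethylsilyl)oxy]-6-hydroxycyclohexa-1,3-dien-1-yl]methyl benzoate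
Product: 7 [(1R,2S,3S,6R)-3-[(tert-butyldimethylsilyl)oxy]-1,2,6-trihydroxycyclohex-4-en-1-yl]methyl benzoate, via cyclic osmate ester 6 (not isolated)
Conditions: OsO4 (1.05 equiv), TMEDA (1.1 equiv), CH2Cl2, −78 °C; then sat. aq. NaHSO3, THF, 50 °C
Reagents that add atoms: osmium tetroxide, O=[Os](=O)(=O)=O
Why: OsO4 bound to TMEDA is an electron-rich oxidant whose oxo ligands are strong hydrogen-bond acceptors, and the free C2 hydroxyl of 5 donates to one of them, holding the reagent on the face of that hydroxyl above the adjacent C1=C6 bond. A concerted [3+2] cycloaddition then forms both C–O bonds from the same face and gives the TMEDA-chelated osmate ester of hexavalent osmium 6, which reductive hydrolysis with bisulfite cleaves to 7. The closest known reaction type is the hydrogen-bond-directed syn-dihydroxylation of cyclic allylic alcohols with OsO4 and TMEDA, which reverses the anti preference of undirected osmylation. No ring of the target is closed; the only ring formed is the transient five-membered osmate ester, closed suprafacially on the alkene. Both new stereocentres, C1 and C6, are set by the C2 carbinol stereocentre through this hydrogen bond, and only C1 has to last because C6 is oxidised in step 5. The step needs site selectivity for C1=C6 over C4=C5 and attack on the face that also carries the C3 silyloxy group: the only hydrogen-bond donor is allylic to C1=C6 but merely homoallylic to C4=C5, the silyl ether oxygen is a poor acceptor and cannot direct, and C1=C6 is the more substituted, more electron-rich alkene. With the C2 hydroxyl pseudoaxial, which avoids allylic strain with the C1 side chain, the cis C3 silyloxy group is pseudoequatorial and leaves the upper face of C1=C6 open. One equivalent of oxidant at −78 °C guards against a second osmylation.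

Step 5
Reactants: 7 [(1R,2S,3S,6R)-3-[(tert-butyldimethylsilyl)oxy]-1,2,6-trihydroxycyclohex-4-en-1-yl]methyl benzoate
Product: 8 [(1S,2S,3S)-3-[(tert-butyldimethylsilyl)oxy]-1,2-dihydroxy-6-oxocyclohex-4-en-1-yl]methyl benzoate
Conditions: MnO2 (activated, excess), CH2Cl2, rt
Reagents that add atoms: none
Why: Selective allylic oxidation: the C6 carbinol is the only free allylic hydroxyl, since C3 is silylated, the C2 hydroxyl is not allylic and the C1 hydroxyl is tertiary. The C6 stereocentre is removed and the neutral heterogeneous oxidant should leave the esters in place.

Step 6
Reactants: 8 [(1S,2S,3S)-3-[(tert-butyldimethylsilyl)oxy]-1,2-dihydroxy-6-oxocyclohex-4-en-1-yl]methyl benzoate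
Product: 9 [(1S,2S,3S)-1,2,3-trihydroxy-6-oxocyclohex-4-en-1-yl]methyl benzoate
Conditions: HF·pyridine, pyridine, THF, 0 °C → rt
Reagents that add atoms: none
Why: Desilylation driven by Si–F bond formation; the buffered acidic fluoride source generates no alkoxide, so benzoyl migration and retro-aldol cleavage of the β-hydroxy ketone should be avoided.

Step 7
Reactants: 9 [(1S,2S,3S)-1,2,3-trihydroxy-6-oxocyclohex-4-en-1-yl]methyl benzoate; 10 benzoic acid
Product: 11 [(1S,2S,3R)-3-(benzoyloxy)-1,2-dihydroxy-6-oxocyclohex-4-en-1-yl]methyl benzoate (zeylenone)
Conditions: PPh3, DIAD (betaine preformed), THF, 0 °C → rt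
Reagents that add atoms: none
Why: Mitsunobu esterification, as used for inversion of 4-hydroxycyclohex-2-enones: the allylic C3 hydroxyl is activated as its oxyphosphonium ion and displaced by benzoate in an SN2 step with inversion, which sets the trans C2/C3 relationship. The C2 carbinol is neopentyl-like next to the quaternary C1 and the C1 hydroxyl is tertiary, so neither should be substituted. Aromatisation is blocked by the quaternary C1, and ionisation is disfavoured by the enone.

Step 8
Reactants: 11 [(1S,2S,3R)-3-(benzoyloxy)-1,2-dihydroxy-6-oxocyclohex-4-en-1-yl]methyl benzoate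
Product: 12 [(1S,2S,3R)-2-(acetyloxy)-3-(benzoyloxy)-1-hydroxy-6-oxocyclohex-4-en-1-yl]methyl benzoate
Conditions: Ac2O, pyridine, DMAP (cat.), CH2Cl2, 0 °C
Reagents that add atoms: acetic anhydride, CC(=O)OC(C)=O
Why: Nucleophile-catalysed acetylation of the secondary C2 hydroxyl; the tertiary α-ketol hydroxyl is far slower. Low temperature and a weak base should keep the benzoates in place and avoid elimination.

## Compound list

1 | (1S,2S)-3-bromocyclohexa-3,5-diene-1,2-diol | O[C@H]1[C@@H](O)C=CC=C1Br | starting material
2 | (1S,6S)-2-bromo-6-[(tert-butyldimethylsilyl)oxy]cyclohexa-2,4-dien-1-ol | O[C@H]1[C@@H](O[Si](C)(C)C(C)(C)C)C=CC=C1Br | intermediate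
3 | (tributylstannyl)methanol | CCCC[Sn](CCCC)(CCCC)CO | starting material
4 | (1R,6S)-6-[(tert-butyldimethylsilyl)oxy]-2-(hydroxymethyl)cyclohexa-2,4-dien-1-ol | O[C@H]1[C@@H](O[Si](C)(C)C(C)(C)C)C=CC=C1CO | intermediate
5 | [(5S,6R)-5-[(tert-butyldimethylsilyl)oxy]-6-hydroxycyclohexa-1,3-dien-1-yl]methyl benzoate (5,6-cis) | O[C@H]1[C@@H](O[Si](C)(C)C(C)(C)C)C=CC=C1COC(=O)c1ccccc1 | intermediate
6 | cyclic osmate ester of hexavalent osmium across C1 and C6 of 5, chelated by TMEDA (ligand written as a separate component) | O[C@H]1[C@@H](O[Si](C)(C)C(C)(C)C)C=C[C@@H](O[Os]2(=O)=O)[C@]1(O2)COC(=O)c1ccccc1.CN(C)CCN(C)C | intermediate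
7 | [(1R,2S,3S,6R)-3-[(tert-butyldimethylsilyl)oxy]-1,2,6-trihydroxycyclohex-4-en-1-yl]methyl benzoate (all-cis) | O[C@H]1[C@@H](O[Si](C)(C)C(C)(C)C)C=C[C@@H](O)[C@]1(O)COC(=O)c1ccccc1 | intermediate
8 | [(1S,2S,3S)-3-[(tert-butyldimethylsilyl)oxy]-1,2-dihydroxy-6-oxocyclohex-4-en-1-yl]methyl benzoate | O[C@H]1[C@@H](O[Si](C)(C)C(C)(C)C)C=CC(=O)[C@]1(O)COC(=O)c1ccccc1 | intermediate
9 | [(1S,2S,3S)-1,2,3-trihydroxy-6-oxocyclohex-4-en-1-yl]methyl benzoate | O[C@H]1[C@@H](O)C=CC(=O)[C@]1(O)COC(=O)c1ccccc1 | intermediate
10 | benzoic acid | OC(=O)c1ccccc1 | starting material
11 | [(1S,2S,3R)-3-(benzoyloxy)-1,2-dihydroxy-6-oxocyclohex-4-en-1-yl]methyl benzoate (zeylenone) | O[C@H]1[C@H](OC(=O)c2ccccc2)C=CC(=O)[C@]1(O)COC(=O)c1ccccc1 | intermediate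
12 | [(1S,2S,3R)-2-(acetyloxy)-3-(benzoyloxy)-1-hydroxy-6-oxocyclohex-4-en-1-yl]methyl benzoate (2-O-acetylzeylenone) | CC(=O)O[C@H]1[C@H](OC(=O)c2ccccc2)C=CC(=O)[C@]1(O)COC(=O)c1ccccc1 | target

## Step count and risk

Total: 8 steps. Longest linear sequence: 8 steps (1 to 12).

**Step 4 (key step).** The likeliest failure is loss of site or face control. Undirected osmylation of the less substituted C4=C5 bond, or anti addition to C1=C6, could compete because both are sterically easier than delivery to the trisubstituted alkene on the face that carries two oxygens. The fallback replaces the osmylation by a hydroxyl-bound epoxidation. Starting from 5, VO(acac)2 and t-BuOOH in CH2Cl2 at 0 °C should oxidise only the alkene next to the coordinated C2 hydroxyl, syn to it, and give [3-[(tert-butyldimethylsilyl)oxy]-2-hydroxy-7-oxabicyclo[4.1.0]hept-4-en-1-yl]methyl benzoate (all-cis) F1. Dilute HClO4 in THF–water at 0 °C should open the vinyl epoxide at the allylic C6 and leave the C1–O bond and its configuration untouched, giving [(1R,2S,3S,6S)-3-[(tert-butyldimethylsilyl)oxy]-1,2,6-trihydroxycyclohex-4-en-1-yl]methyl benzoate F2. The configuration at C6 does not matter, since MnO2 oxidation of F2 returns to the route at 8.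

**Step 7.** The cis C2/C3 diol of 9 may form a cyclic phosphorane, and the benzoate may then end up on the wrong oxygen or be delivered with retention by acyl transfer; elimination towards a dienone is also possible. The fallback removes the ambiguity by changing the order of acylation. Starting from 8, Ac2O, pyridine and catalytic DMAP should give [(1S,2S,3S)-2-(acetyloxy)-3-[(tert-butyldimethylsilyl)oxy]-1-hydroxy-6-oxocyclohex-4-en-1-yl]methyl benzoate F3. HF·pyridine would then free the C3 hydroxyl under acidic conditions, where acetyl migration is slow, to give [(1S,2S,3S)-2-(acetyloxy)-1,3-dihydroxy-6-oxocyclohex-4-en-1-yl]methyl benzoate F4. Its only secondary hydroxyl is the allylic one at C3, and Mitsunobu esterification with 10 returns directly to the route at 12.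

**Step 2.** Transfer of an sp3 group from tin is slow, and during heating the dienol may dehydrate to an aromatic ring under the influence of the tin halide formed, or dimerise by cycloaddition. The fallback builds the C1 branch in two steps without tin. Starting from 2, methoxycarbonylation (Pd(OAc)2, PPh3, Et3N, MeOH, CO 1 atm, 60 °C) should give methyl (5S,6R)-5-[(tert-butyldimethylsilyl)oxy]-6-hydroxycyclohexa-1,3-diene-1-carboxylate F5, a dienoate that is less prone to ionisation. Reduction with i-Bu2AlH in CH2Cl2 at −78 °C returns to the route at 4.

**Step 1.** Discrimination between the two secondary hydroxyls may be incomplete, giving bis-silylation or some proximal silyl ether. The fallback moves the silylation to a stage where the C1 substituent is larger. Starting from 1, Stille coupling with 3 on the free diol would give (1S,2R)-3-(hydroxymethyl)cyclohexa-3,5-diene-1,2-diol F6, and primary benzoylation at −40 °C would give [(5S,6R)-5,6-dihydroxycyclohexa-1,3-dien-1-yl]methyl benzoate F7. Its proximal hydroxyl is flanked by the CH2OBz-bearing carbon, and silylation with TBSCl and imidazole returns to the route at 5.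

## Further compounds

F1 | step 4 | [3-[(tert-butyldimethylsilyl)oxy]-2-hydroxy-7-oxabicyclo[4.1.0]hept-4-en-1-yl]methyl benzoate (epoxide cis to the 2-hydroxyl and the 3-silyloxy group) | O[C@H]1[C@@H](O[Si](C)(C)C(C)(C)C)C=C[C@@H](O2)[C@]12COC(=O)c1ccccc1
F2 | step 4 | [(1R,2S,3S,6S)-3-[(tert-butyldimethylsilyl)oxy]-1,2,6-trihydroxycyclohex-4-en-1-yl]methyl benzoate | O[C@H]1[C@@H](O[Si](C)(C)C(C)(C)C)C=C[C@H](O)[C@]1(O)COC(=O)c1ccccc1
F3 | step 7 | [(1S,2S,3S)-2-(acetyloxy)-3-[(tert-butyldimethylsilyl)oxy]-1-hydroxy-6-oxocyclohex-4-en-1-yl]methyl benzoate | CC(=O)O[C@H]1[C@@H](O[Si](C)(C)C(C)(C)C)C=CC(=O)[C@]1(O)COC(=O)c1ccccc1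
F4 | step 7 | [(1S,2S,3S)-2-(acetyloxy)-1,3-dihydroxy-6-oxocyclohex-4-en-1-yl]methyl benzoate | CC(=O)O[C@H]1[C@@H](O)C=CC(=O)[C@]1(O)COC(=O)c1ccccc1
F5 | step 2 | methyl (5S,6R)-5-[(tert-butyldimethylsilyl)oxy]-6-hydroxycyclohexa-1,3-diene-1-carboxylate | O[C@H]1[C@@H](O[Si](C)(C)C(C)(C)C)C=CC=C1C(=O)OC
F6 | step 1 | (1S,2R)-3-(hydroxymethyl)cyclohexa-3,5-diene-1,2-diol | O[C@H]1[C@@H](O)C=CC=C1CO
F7 | step 1 | [(5S,6R)-5,6-dihydroxycyclohexa-1,3-dien-1-yl]methyl benzoate | O[C@H]1[C@@H](O)C=CC=C1COC(=O)c1ccccc1
A1 | alternative 1 | 6-hydroxy-4-(4-methoxybenzyloxy)-6-[(4-methoxybenzyloxy)methyl]-5-(tert-butyldimethylsilyloxy)cyclohex-2-en-1-one | CC(C)(C)[Si](C)(C)O[C@H]1[C@H](OCc2ccc(OC)cc2)C=CC(=O)[C@]1(O)COCc1ccc(OC)cc1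
A2 | alternative 1 | 1-[1-hydroxy-4-(4-methoxybenzyloxy)-5-(tert-butyldimethylsilyloxy)cyclopent-2-en-1-yl]-2-(4-methoxybenzyloxy)ethan-1-one (4,5-trans, hydroxyl cis to the silyloxy group) | O=C(COCc1ccc(OC)cc1)[C@@]1(O)C=C[C@@H](OCc2ccc(OC)cc2)[C@@H]1O[Si](C)(C)C(C)(C)C
A3 | alternative 2 | cis-2-acetoxy-1-formylcyclohex-3-en-1-yl benzoate | CC(=O)O[C@H]1C=CCC[C@]1(OC(=O)c1ccccc1)C=O
A4 | alternative 2 | 2-(benzoyloxy)acrolein | C=C(OC(=O)c1ccccc1)C=O
A5 | alternative 2 | (E)-1-acetoxybuta-1,3-diene | CC(=O)O/C=C/C=C
A6 | alternative 3 | (2-hydroxy-7-oxabicyclo[4.1.0]hept-3-en-2-yl)methyl benzoate (hydroxyl cis to the epoxide) | O1[C@H]2[C@@H]1CC=C[C@]2(O)COC(=O)c1ccccc1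
A7 | alternative 3 | (1-hydroxycyclohexa-2,5-dien-1-yl)methyl benzoate | OC1(COC(=O)c2ccccc2)C=CCC=C1
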